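**Retrosynthetic overview**
- The target is cut at the aryl–acyl bond: C‑6 acylation of a 5‑hydroxy‑7‑methoxy‑8‑prenyl‑2,2‑dimethylchromene with 4‑hydroxyphenylacetic acid (that aryl ring is bought).
- The chromenol is made in one flask from two acyclic pieces: a 3‑methoxy‑4‑prenyl vinylketene plus a siloxyalkyne carrying a CH(OMe)CH=CMe2 arm.
- Ring order in that flask: central benzene ring first ([2+2], 4π opening, 6π closure), then the pyran (loss of MeOH to an o‑quinone methide, oxa‑6π closure). The cycloaddition regiochemistry fixes the OMe, prenyl, O‑pyran and OH positions.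
- Vinylketene precursor: γ‑prenylation of methyl 3‑methoxybut‑2‑enoate, then saponification.
- Siloxyalkyne: acetylene + prenal (alkynylation/O‑methylation), then acetylide oxidation to the ynolate and O‑silylation.

Assumption: the target has no stereocentre and no stereogenic double bond, so it is one achiral compound; stereocentres in intermediates are racemic and are erased in step 5.
Convention: lithium or ammonium salts that are only the conjugate bases of listed compounds (ester enolate, acetylides, carboxylate, phenoxide) are not numbered separately.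

**Step 1**
Reactants: 1 methyl (2E)-3-methoxybut-2-enoate; 2 1-bromo-3-methylbut-2-ene (prenyl bromide)
Product: 3 methyl (2E)-3-methoxy-7-methylocta-2,6-dienoate
Conditions: LDA, THF, DMPU, −78 °C; then 2, −78→−20 °C
Reagents that add atoms: none
Why: γ‑Deprotonation of the vinylogous carbonate gives the extended enolate, which the primary allylic bromide alkylates at the γ‑carbon (vinylogous enolate alkylation, SN2), restoring the conjugated β‑methoxy enoate; no stereocentre is formed and either alkene geometry converges on the same ketene in step 5.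

**Step 2**
Reactants: 3 methyl (2E)-3-methoxy-7-methylocta-2,6-dienoate
Product: 4 (2E)-3-methoxy-7-methylocta-2,6-dienoic acid
Conditions: LiOH, THF/MeOH/H2O, 40 °C; then 1 M HCl to pH 3, 0 °C
Reagents that add atoms: lithium hydroxide, [Li+].[OH-]
Why: Ester saponification (BAc2); the β‑methoxy enoate is a vinylogous carbonate that tolerates hydroxide and brief cold acidification, and the trisubstituted alkene is inert.

**Step 3**
Reactants: 5 acetylene; 6 3-methylbut-2-enal (prenal)
Product: 8 3-methoxy-5-methylhex-4-en-1-yne (racemic), via lithium propargylic alkoxide 7 (not isolated)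
Conditions: n-BuLi, THF, −78 °C (excess 5); 6, −78 °C; MeI, DMPU, −78 °C→rt
Reagents that add atoms: iodomethane, CI
Why: 1,2‑Addition of monolithium acetylide to the enal carbonyl, then Williamson O‑methylation of the lithium alkoxide in the same flask; the new stereocentre is deliberately racemic because it becomes the sp2 C‑4 of the chromene in step 5.

**Step 4**
Reactants: 8 3-methoxy-5-methylhex-4-en-1-yne
Product: 10 triisopropyl[(3-methoxy-5-methylhex-4-en-1-yn-1-yl)oxy]silane (racemic), via lithium ynolate 9 (not isolated)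
Conditions: n-BuLi, THF, −78 °C; t-BuOOLi (from t-BuOOH, LiHMDS), −78→0 °C; TIPSOTf, −78→0 °C
Reagents that add atoms: tert-butyl hydroperoxide, CC(C)(C)OO; triisopropylsilyl trifluoromethanesulfonate, CC(C)[Si](OS(=O)(=O)C(F)(F)F)(C(C)C)C(C)C
Why: Oxidation of the lithium acetylide by lithium tert‑butyl peroxide gives the lithium ynolate (Julia ynolate synthesis), which the bulky silyl triflate traps on oxygen to give the TIPS ynol ether; the allylic methyl ether and the alkene are untouched.

**Step 5 (key step)**
Reactants: 4 (2E)-3-methoxy-7-methylocta-2,6-dienoic acid; 10 triisopropyl[(3-methoxy-5-methylhex-4-en-1-yn-1-yl)oxy]silane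
Product: 18 7-methoxy-2,2-dimethyl-8-(3-methylbut-2-en-1-yl)-2H-chromen-5-ol, via acid chloride 11 (not isolated), via vinylketene 12 (not isolated), via vinylcyclobutenone 13 (not isolated), via dienylketene 14 (not isolated), via benzylic ether phenol 15 (not isolated), via o-quinone methide 16 (not isolated), via TIPS chromenyl ether 17 (not isolated)
Conditions: (COCl)2, cat. DMF, CH2Cl2, 0 °C→rt, evaporate; 10, Et3N, PhMe, 0→25 °C; 110 °C; TBAF, THF, 0 °C; AcOH
Reagents that add atoms: none
Why: Proposed new method: Et3N 1,4‑dehydrochlorinates 11 to vinylketene 12, which adds [2+2] to the electron‑rich siloxyalkyne (ketene carbonyl carbon to the alkyne carbon remote from oxygen) to give 13; on heating, 13 opens (4π) to dienylketene 14, closes (6π) and tautomerises to phenol 15, whose new OH lies next to the CH(OMe)CH=CMe2 arm, so loss of methanol (helped by Et3NH+Cl−) gives o‑quinone methide 16 and oxa‑6π electrocyclisation closes the pyran to 17, so both rings form in one thermal operation with every substituent placed by the cycloaddition regiochemistry and the racemic centres erased; the closest known reactions are the Danheiser vinylketene/siloxyalkyne benzannulation and the benzannulation/o‑quinone methide/electrocyclisation chromene synthesis from chromium carbenes, and fluoride finally cleaves the aryl TIPS ether.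

**Step 6**
Reactants: 18 7-methoxy-2,2-dimethyl-8-(3-methylbut-2-en-1-yl)-2H-chromen-5-ol; 19 4-hydroxyphenylacetic acid
Product: 22 1-[5-hydroxy-7-methoxy-2,2-dimethyl-8-(3-methylbut-2-en-1-yl)-2H-chromen-6-yl]-2-(4-hydroxyphenyl)ethan-1-one (target), via mixed anhydride 20 (not isolated), via aryl trifluoroacetate 21 (not isolated)
Conditions: TFAA (2 equiv), CH2Cl2, 0 °C (19 added to TFAA); 18, −20→0 °C; aq NaHCO3, MeOH, rt
Reagents that add atoms: none
Why: Friedel–Crafts acylation by a mixed carboxylic–trifluoroacetic anhydride: C‑6 is the only free ring carbon and is ortho, ortho and para to three oxygen donors, so it is acylated at low temperature without a Lewis acid, while the transient trifluoroacetyl mask on the distal phenol is hydrolysed in the bicarbonate work‑up and the new ketone is held by the hydrogen bond to 5‑OH.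

**Compound list**
1 | methyl (2E)-3-methoxybut-2-enoate | COC(=O)/C=C(\C)OC | starting material
2 | 1-bromo-3-methylbut-2-ene (prenyl bromide) | CC(C)=CCBr | starting material
3 | methyl (2E)-3-methoxy-7-methylocta-2,6-dienoate | COC(=O)/C=C(\CCC=C(C)C)OC | intermediate
4 | (2E)-3-methoxy-7-methylocta-2,6-dienoic acid | OC(=O)/C=C(\CCC=C(C)C)OC | intermediate
5 | acetylene (ethyne) | C#C | starting material
6 | 3-methylbut-2-enal (prenal) | CC(C)=CC=O | starting material
7 | lithium 5-methylhex-4-en-1-yn-3-olate (racemic, not isolated) | [Li+].[O-]C(C#C)C=C(C)C | intermediate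
8 | 3-methoxy-5-methylhex-4-en-1-yne (racemic) | COC(C#C)C=C(C)C | intermediate
9 | lithium 3-methoxy-5-methylhex-4-en-1-yn-1-olate (racemic ynolate, not isolated) | [Li+].[O-]C#CC(OC)C=C(C)C | intermediate
10 | triisopropyl[(3-methoxy-5-methylhex-4-en-1-yn-1-yl)oxy]silane (racemic) | CC(C)[Si](OC#CC(OC)C=C(C)C)(C(C)C)C(C)C | intermediate
11 | (2E)-3-methoxy-7-methylocta-2,6-dienoyl chloride (not isolated) | ClC(=O)/C=C(\CCC=C(C)C)OC | intermediate
12 | 3-methoxy-7-methylocta-1,3,6-trien-1-one (vinylketene, not isolated) | O=C=CC(OC)=CCC=C(C)C | intermediate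
13 | 2-(1-methoxy-3-methylbut-2-en-1-yl)-4-(1-methoxy-5-methylhexa-1,4-dien-1-yl)-3-[(triisopropylsilyl)oxy]cyclobut-2-en-1-one (diastereomer mixture, not isolated) | O=C1C(C(OC)C=C(C)C)=C(O[Si](C(C)C)(C(C)C)C(C)C)C1C(OC)=CCC=C(C)C | intermediate
14 | 5-methoxy-2-(1-methoxy-3-methylbut-2-en-1-yl)-9-methyl-3-[(triisopropylsilyl)oxy]deca-1,3,5,8-tetraen-1-one (dienylketene, not isolated) | O=C=C(C(OC)C=C(C)C)C(O[Si](C(C)C)(C(C)C)C(C)C)=CC(OC)=CCC=C(C)C | intermediate
15 | 5-methoxy-2-(1-methoxy-3-methylbut-2-en-1-yl)-6-(3-methylbut-2-en-1-yl)-3-[(triisopropylsilyl)oxy]phenol (racemic, not isolated) | COc1cc(O[Si](C(C)C)(C(C)C)C(C)C)c(C(OC)C=C(C)C)c(O)c1CC=C(C)C | intermediate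
16 | 3-methoxy-6-(3-methylbut-2-en-1-ylidene)-2-(3-methylbut-2-en-1-yl)-5-[(triisopropylsilyl)oxy]cyclohexa-2,4-dien-1-one (o-quinone methide, not isolated) | O=C1C(=CC=C(C)C)C(O[Si](C(C)C)(C(C)C)C(C)C)=CC(OC)=C1CC=C(C)C | intermediate
17 | {[7-methoxy-2,2-dimethyl-8-(3-methylbut-2-en-1-yl)-2H-chromen-5-yl]oxy}triisopropylsilane (not isolated) | COc1cc(O[Si](C(C)C)(C(C)C)C(C)C)c2C=CC(C)(C)Oc2c1CC=C(C)C | intermediate
18 | 7-methoxy-2,2-dimethyl-8-(3-methylbut-2-en-1-yl)-2H-chromen-5-ol | COc1cc(O)c2C=CC(C)(C)Oc2c1CC=C(C)C | intermediate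
19 | 4-hydroxyphenylacetic acid | OC(=O)Cc1ccc(O)cc1 | starting material
20 | [4-(trifluoroacetoxy)phenyl]acetic trifluoroacetic anhydride (not isolated) | O=C(Cc1ccc(OC(=O)C(F)(F)F)cc1)OC(=O)C(F)(F)F | intermediate
21 | 4-{2-[5-hydroxy-7-methoxy-2,2-dimethyl-8-(3-methylbut-2-en-1-yl)-2H-chromen-6-yl]-2-oxoethyl}phenyl trifluoroacetate (not isolated) | COc1c(CC=C(C)C)c2OC(C)(C)C=Cc2c(O)c1C(=O)Cc1ccc(OC(=O)C(F)(F)F)cc1 | intermediate
22 | 1-[5-hydroxy-7-methoxy-2,2-dimethyl-8-(3-methylbut-2-en-1-yl)-2H-chromen-6-yl]-2-(4-hydroxyphenyl)ethan-1-one | COc1c(CC=C(C)C)c2c(c(O)c1C(=O)Cc1ccc(O)cc1)C=CC(C)(C)O2 | target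

**Totals and risks**
Total step count: 6. Longest linear sequence: 4 steps (1→2→5→6, or equally 3→4→5→6).

Most likely to fail, in order:

Step 5. The vinylketene may dimerise before the [2+2], and the benzylic methyl ether of 15 may not ionise cleanly to the quinone methide. The fallback builds the two rings one after the other; it sets out from 5 and 4 and rejoins the route at 17. The lithium acetylide of 5 is oxidised with t‑BuOOLi and silylated to (ethynyloxy)triisopropylsilane F2. The same vinylketene benzannulation (4 via 11 and 12, toluene, 25 then 110 °C) with F2 gives 3-methoxy-2-(3-methylbut-2-en-1-yl)-5-[(triisopropylsilyl)oxy]phenol F3, whose only free position ortho to the OH is the future C‑4a. F3 is then condensed with prenal 6 (ethylenediammonium diacetate, xylene, 140 °C) to close the pyran by the classical aldol/dehydration/oxa‑6π annulation, giving 17, which TBAF converts to 18.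

Step 6. The trifluoroacetic acid released can protonate the electron‑rich chromene and prenyl alkenes, and O‑acylation of the 5‑OH can compete with C‑acylation. The fallback replaces electrophilic substitution by directed metalation; it sets out from 18 and 19 and rejoins at 22. 18 is protected as 7-methoxy-5-(methoxymethoxy)-2,2-dimethyl-8-(3-methylbut-2-en-1-yl)-2H-chromene F4 (MOMCl, i‑Pr2NEt). 19 is converted to 2-(4-hydroxyphenyl)-N-methoxy-N-methylacetamide F5 (MeNHOMe·HCl, EDC) and then to N-methoxy-2-[4-(methoxymethoxy)phenyl]-N-methylacetamide F6 (MOMCl, i‑Pr2NEt). F4 is lithiated at C‑6, the site between OMOM and OMe (n‑BuLi, THF, 0 °C), and added to F6 at −78 °C to give 1-[7-methoxy-5-(methoxymethoxy)-2,2-dimethyl-8-(3-methylbut-2-en-1-yl)-2H-chromen-6-yl]-2-[4-(methoxymethoxy)phenyl]ethan-1-one F7. Both MOM groups are removed with 2 M HCl in MeOH at 40 °C to give 22.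

Step 1. α‑ instead of γ‑alkylation, or dialkylation, of the extended enolate would lower the yield of 3. The fallback uses a β‑keto ester dianion instead; it sets out from 2 and rejoins at 3. The dianion of methyl acetoacetate (2 equiv LDA, THF, 0 °C) is alkylated with 2 at the terminal carbon to give methyl 7-methyl-3-oxooct-6-enoate F1, which is converted to the methyl enol ether 3 with trimethyl orthoformate and catalytic H2SO4 in MeOH (rt, then distillation).

**Further compounds**
F1 | step 1 | methyl 7-methyl-3-oxooct-6-enoate | COC(=O)CC(=O)CCC=C(C)C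
F2 | step 5 | (ethynyloxy)triisopropylsilane | C#CO[Si](C(C)C)(C(C)C)C(C)C
F3 | step 5 | 3-methoxy-2-(3-methylbut-2-en-1-yl)-5-[(triisopropylsilyl)oxy]phenol | COc1cc(O[Si](C(C)C)(C(C)C)C(C)C)cc(O)c1CC=C(C)C
F4 | step 6 | 7-methoxy-5-(methoxymethoxy)-2,2-dimethyl-8-(3-methylbut-2-en-1-yl)-2H-chromene | COCOc1cc(OC)c(CC=C(C)C)c2OC(C)(C)C=Cc12
F5 | step 6 | 2-(4-hydroxyphenyl)-N-methoxy-N-methylacetamide | CON(C)C(=O)Cc1ccc(O)cc1
F6 | step 6 | N-methoxy-2-[4-(methoxymethoxy)phenyl]-N-methylacetamide | CON(C)C(=O)Cc1ccc(OCOC)cc1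
F7 | step 6 | 1-[7-methoxy-5-(methoxymethoxy)-2,2-dimethyl-8-(3-methylbut-2-en-1-yl)-2H-chromen-6-yl]-2-[4-(methoxymethoxy)phenyl]ethan-1-one | COCOc1c(C(=O)Cc2ccc(OCOC)cc2)c(OC)c(CC=C(C)C)c2OC(C)(C)C=Cc12
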